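The flavanone ring C is disconnected across C3–C4 and O1–C2. O1, C8a, C4a and C4 come from a ring A ortho-quinone methide, and C2–C3, already carrying ring B and the flavon-8-yl group trans to each other, is an E-stilbene. One acid-catalysed inverse-demand hetero-Diels–Alder reaction therefore closes ring C, makes both bonds and sets C2 and C3. The alkene partner is an 8-styrylapigenin whose O7 already bears the sulfate as its 2,2,2-trichloroethyl diester, an acid-stable acceptor that sharpens the alkene polarisation and leaves with the benzyl ethers at the end. The diene precursor is a benzyl-protected ortho-hydroxybenzyl alcohol.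

Key step: step 10

Remark on stereochemistry: the target string encodes 2R,3S with ring B and the flavonyl group trans; the same descriptors hold for the C4-methylene cycloadduct, so no structure needed correction.
Assumption 1: the sense of induction of the chiral acid cannot be fixed in advance; the (R)-catalyst is written and its mirror image would be used if a first run gives the (2S,3R) series.
Assumption 2: the target is taken as the free hydrogen sulfate drawn and is liberated from its ammonium salt only at the end, in the cold.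

Step 1
Reactants: 1 2,4,6-trihydroxybenzaldehyde
Product: 2 4,6-bis(benzyloxy)-2-hydroxybenzaldehyde
Conditions: BnBr (2.1 equiv), K2CO3 (2.2 equiv), DMF, 0 °C to rt
Reagents that add atoms: benzyl bromide, BrCc1ccccc1
Why: Williamson etherification should stop at the dibenzyl ether because the hydroxyl hydrogen-bonded to the formyl group is the least acidic and least nucleophilic of the three.

Step 2
Reactants: 2 4,6-bis(benzyloxy)-2-hydroxybenzaldehyde
Product: 3 3,5-bis(benzyloxy)-2-(hydroxymethyl)phenol
Conditions: NaBH4 (1.2 equiv), THF–EtOH, 0 °C; aq. NH4Cl quench, used fresh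
Reagents that add atoms: none
Why: Borohydride reduction of the aldehyde should give the benzylic alcohol, with low temperature and a neutral quench guarding against over-reduction and acid-induced self-condensation of this electron-rich alcohol.

Step 3
Reactants: 4 4-acetoxystyrene
Product: 6 4-(benzyloxy)styrene, via potassium 4-vinylphenoxide 5 (not isolated)
Conditions: KOH (2.0 equiv), EtOH, 0 °C to rt; then BnBr (1.05 equiv), rt
Reagents that add atoms: benzyl bromide, BrCc1ccccc1
Why: Ester saponification followed in the same flask by Williamson etherification should give the ether without isolating the polymerisation-prone 4-vinylphenol.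

Step 4
Reactants: 7 apigenin
Product: 8 7-O-(methoxymethyl)apigenin
Conditions: MOMCl (1.05 equiv), iPr2NEt (1.2 equiv), DMF, 0 °C
Reagents that add atoms: chloromethyl methyl ether, COCCl
Why: O-alkylation with one equivalent should go to O7, the most acidic phenol (conjugated to the C4 carbonyl), since O5 is locked in the chelate and O4' is less acidic.

Step 5
Reactants: 8 7-O-(methoxymethyl)apigenin
Product: 9 5,4'-di-O-benzyl-7-O-(methoxymethyl)apigenin
Conditions: BnBr (3 equiv), K2CO3 (4 equiv), DMF, 60 °C
Reagents that add atoms: benzyl bromide, BrCc1ccccc1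
Why: Williamson etherification under forcing conditions should benzylate O4' and also the chelated O5, and the base-stable MOM acetal should survive.

Step 6
Reactants: 9 5,4'-di-O-benzyl-7-O-(methoxymethyl)apigenin
Product: 10 8-iodo-5,4'-di-O-benzyl-7-O-(methoxymethyl)apigenin
Conditions: NIS (1.1 equiv), DMF, rt, dark
Reagents that add atoms: N-iodosuccinimide, O=C1CCC(=O)N1I
Why: Electrophilic aromatic iodination of a 5,7-dialkoxyflavone should go to C8 (para to O5, ortho to O7) because, with O5 alkylated, no chelated hydroxyl directs to C6, and ring B is less activated.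

Step 7
Reactants: 10 8-iodo-5,4'-di-O-benzyl-7-O-(methoxymethyl)apigenin; 6 4-(benzyloxy)styrene
Product: 11 (E)-8-[2-(4-benzyloxyphenyl)ethenyl]-5,4'-di-O-benzyl-7-O-(methoxymethyl)apigenin
Conditions: Pd(OAc)2 (5 mol%), P(o-tol)3 (12 mol%), Et3N (3 equiv), DMF, 100 °C
Reagents that add atoms: none
Why: The Mizoroki–Heck reaction (oxidative addition of the aryl iodide to zerovalent palladium, syn insertion at the terminal styrene carbon, syn β-hydride elimination) should give the E-stilbene.

Step 8
Reactants: 11 (E)-8-[2-(4-benzyloxyphenyl)ethenyl]-5,4'-di-O-benzyl-7-O-(methoxymethyl)apigenin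
Product: 12 (E)-8-[2-(4-benzyloxyphenyl)ethenyl]-5,4'-di-O-benzylapigenin (free 7-OH)
Conditions: TsOH·H2O (0.2 equiv), MeOH–CH2Cl2, 40 °C
Reagents that add atoms: none
Why: Acid-catalysed acetal exchange with methanol should remove the aryl MOM ether, while catalytic acid at this temperature should not touch the benzyl ethers or protonate the stilbene.

Step 9
Reactants: 12 (E)-8-[2-(4-benzyloxyphenyl)ethenyl]-5,4'-di-O-benzylapigenin (free 7-OH)
Product: 13 (E)-8-[2-(4-benzyloxyphenyl)ethenyl]-5,4'-di-O-benzylapigenin 7-(2,2,2-trichloroethyl sulfate)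
Conditions: Cl3CCH2OSO2Cl (1.5 equiv), Et3N (2 equiv), DMAP (0.5 equiv), THF, 0 °C to rt
Reagents that add atoms: 2,2,2-trichloroethyl chlorosulfate, ClS(=O)(=O)OCC(Cl)(Cl)Cl
Why: DMAP-assisted O-sulfonylation of the only free phenol with a chlorosulfate ester should give the neutral sulfate diester, installed after the palladium step because hot amine base would degrade it.

Step 10
Reactants: 13 (E)-8-[2-(4-benzyloxyphenyl)ethenyl]-5,4'-di-O-benzylapigenin 7-(2,2,2-trichloroethyl sulfate); 3 3,5-bis(benzyloxy)-2-(hydroxymethyl)phenol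
Product: 15 (2R,3S)-trans-flavan cycloadduct (C4 is CH2; 5,7-di-O-benzyl ring A; 4-benzyloxyphenyl at C2; C3 bonded to C8 of the protected flavone sulfate diester), via ortho-quinone methide 14 (not isolated)
Conditions: (R)-3,3'-bis(2,4,6-triisopropylphenyl)-BINOL N-triflylphosphoramide (10 mol%), 4 Å MS, toluene, −20 to 0 °C; 3 (2 equiv) added by syringe pump
Reagents that add atoms: none
Why: The acid should ionise the benzylic alcohol of 3 to the hydrogen-bonded quinone methide 14, whose unsubstituted methide carbon (future C4) is attacked by the stilbene carbon bearing the flavonyl group (future C3) while charge builds on the carbon next to the 4-benzyloxyphenyl ring (future C2), which the methide oxygen (O1) then captures in a concerted but asynchronous inverse-demand hetero-Diels–Alder event. The closest known reaction type is the chiral Brønsted-acid-catalysed [4+2] cycloaddition of ortho-quinone methides from ortho-hydroxybenzyl alcohols with styrenes that carry no hydrogen-bond donor; an unsubstituted methide combined with a stilbene is a substrate extension whose enantioselectivity is unproven. Ring C, the six-membered dihydropyran, is closed by this intermolecular [4+2] cycloaddition, C3–C4 forming ahead of O1–C2. The trans relation of C2 and C3 follows from suprafacial addition to the E-alkene and is also the diequatorial arrangement, and the absolute configuration (2R,3S) is to be set by the chiral counter-anion bound to the methide. The step needs regioselectivity, secured because only the coplanar donor ring B can stabilise the developing cation while the doubly ortho-substituted flavone ring is twisted and deactivated by the sulfate diester and the pyrone carbonyl, and chemoselectivity against self-alkylation of the electron-rich ring of 3, secured by keeping 14 at low concentration through slow addition.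

Step 11
Reactants: 15 (2R,3S)-trans-flavan cycloadduct
Product: 16 (2R,3R,4RS)-flavan-4-ol (C4 epimer mixture; C2 and C3 arranged as in 15)
Conditions: DDQ (1.5 equiv), CH2Cl2–H2O, rt
Reagents that add atoms: water, O
Why: DDQ hydride abstraction at benzylic C4, whose cation is stabilised by O5, O7 and O1 of ring A, followed by capture with water is the known C4 oxidation of benzyl-protected 5,7-dioxygenated flavans; the C2–H is less activated and the sulfate diester is inert.

Step 12
Reactants: 16 (2R,3R,4RS)-flavan-4-ol
Product: 17 (2R,3S)-penta-O-benzyl flavanone–flavone 7''-(2,2,2-trichloroethyl sulfate)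
Conditions: DMP (1.5 equiv), pyridine, CH2Cl2, 0 °C to rt
Reagents that add atoms: none
Why: Periodinane oxidation of the secondary benzylic alcohol under pyridine buffering should give the ketone from both C4 epimers; C3 becomes enolisable, but the 2,3-trans arrangement is the thermodynamically preferred one.

Step 13
Reactants: 17 (2R,3S)-penta-O-benzyl flavanone–flavone 7''-(2,2,2-trichloroethyl sulfate)
Product: 19 CNP0271389.1 [(2R,3S)-naringenin-(3→8)-apigenin 7''-O-sulfate], via ammonium sulfate salt 18 (not isolated)
Conditions: 10% Pd/C, HCO2NH4 (excess), MeOH–THF, rt; filter; then aq. HCl (1.0 equiv), 0 °C, C18 desalting, lyophilisation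
Reagents that add atoms: none
Why: Catalytic transfer hydrogenolysis should cleave the five benzyl ethers and reduce a C–Cl bond of the trichloroethyl group, triggering β-elimination that frees the aryl sulfate monoester under near-neutral conditions that spare ring C; one equivalent of cold acid then gives the hydrogen sulfate.

Compound list
1 | 2,4,6-trihydroxybenzaldehyde | O=Cc1c(O)cc(O)cc1O | starting material
2 | 4,6-bis(benzyloxy)-2-hydroxybenzaldehyde | O=Cc1c(O)cc(OCc2ccccc2)cc1OCc1ccccc1 | intermediate
3 | 3,5-bis(benzyloxy)-2-(hydroxymethyl)phenol | OCc1c(O)cc(OCc2ccccc2)cc1OCc1ccccc1 | intermediate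
4 | 4-acetoxystyrene | C=Cc1ccc(OC(C)=O)cc1 | starting material
5 | potassium 4-vinylphenoxide (not isolated) | C=Cc1ccc([O-])cc1.[K+] | intermediate
6 | 4-(benzyloxy)styrene | C=Cc1ccc(OCc2ccccc2)cc1 | intermediate
7 | apigenin | O=c1cc(-c2ccc(O)cc2)oc2cc(O)cc(O)c12 | starting material
8 | 7-O-(methoxymethyl)apigenin | COCOc1cc(O)c2c(=O)cc(-c3ccc(O)cc3)oc2c1 | intermediate
9 | 5,4'-di-O-benzyl-7-O-(methoxymethyl)apigenin | COCOc1cc(OCc2ccccc2)c2c(=O)cc(-c3ccc(OCc4ccccc4)cc3)oc2c1 | intermediate
10 | 8-iodo-5,4'-di-O-benzyl-7-O-(methoxymethyl)apigenin | COCOc1cc(OCc2ccccc2)c2c(=O)cc(-c3ccc(OCc4ccccc4)cc3)oc2c1I | intermediate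
11 | (E)-8-[2-(4-benzyloxyphenyl)ethenyl]-5,4'-di-O-benzyl-7-O-(methoxymethyl)apigenin | COCOc1cc(OCc2ccccc2)c2c(=O)cc(-c3ccc(OCc4ccccc4)cc3)oc2c1/C=C/c1ccc(OCc2ccccc2)cc1 | intermediate
12 | (E)-8-[2-(4-benzyloxyphenyl)ethenyl]-5,4'-di-O-benzylapigenin, free 7-OH | Oc1cc(OCc2ccccc2)c2c(=O)cc(-c3ccc(OCc4ccccc4)cc3)oc2c1/C=C/c1ccc(OCc2ccccc2)cc1 | intermediate
13 | (E)-8-[2-(4-benzyloxyphenyl)ethenyl]-5,4'-di-O-benzylapigenin 7-(2,2,2-trichloroethyl sulfate) | ClC(Cl)(Cl)COS(=O)(=O)Oc1cc(OCc2ccccc2)c2c(=O)cc(-c3ccc(OCc4ccccc4)cc3)oc2c1/C=C/c1ccc(OCc2ccccc2)cc1 | intermediate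
14 | 3,5-bis(benzyloxy)-6-methylidenecyclohexa-2,4-dien-1-one, ortho-quinone methide (not isolated) | C=C1C(=O)C=C(OCc2ccccc2)C=C1OCc1ccccc1 | intermediate
15 | (2R,3S)-2,3-trans-5,7-bis(benzyloxy)-2-(4-benzyloxyphenyl)-3-(flavon-8-yl)flavan, flavone unit 5-OBn, 4'-OBn, 7-OSO2OCH2CCl3 | C1c2c(OCc3ccccc3)cc(OCc3ccccc3)cc2O[C@@H](c2ccc(OCc3ccccc3)cc2)[C@@H]1c1c(OS(=O)(=O)OCC(Cl)(Cl)Cl)cc(OCc2ccccc2)c2c(=O)cc(-c3ccc(OCc4ccccc4)cc3)oc12 | intermediate
16 | (2R,3R,4RS)-flavan-4-ol of 15, C4 epimer mixture (C3 descriptor changes by priority only) | OC1c2c(OCc3ccccc3)cc(OCc3ccccc3)cc2O[C@@H](c2ccc(OCc3ccccc3)cc2)[C@@H]1c1c(OS(=O)(=O)OCC(Cl)(Cl)Cl)cc(OCc2ccccc2)c2c(=O)cc(-c3ccc(OCc4ccccc4)cc3)oc12 | intermediate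
17 | (2R,3S)-5,7,4'-tri-O-benzylnaringenin-(3→8)-5,4'-di-O-benzylapigenin 7''-(2,2,2-trichloroethyl sulfate) | O=C1c2c(OCc3ccccc3)cc(OCc3ccccc3)cc2O[C@@H](c2ccc(OCc3ccccc3)cc2)[C@@H]1c1c(OS(=O)(=O)OCC(Cl)(Cl)Cl)cc(OCc2ccccc2)c2c(=O)cc(-c3ccc(OCc4ccccc4)cc3)oc12 | intermediate
18 | ammonium salt of the target sulfate (not isolated) | O=C1c2c(O)cc(O)cc2O[C@@H](c2ccc(O)cc2)[C@@H]1c1c(OS(=O)(=O)[O-])cc(O)c2c(=O)cc(-c3ccc(O)cc3)oc12.[NH4+] | intermediate
19 | CNP0271389.1, (2R,3S)-naringenin-(3→8)-apigenin 7''-O-(hydrogen sulfate) | O=C1c2c(O)cc(O)cc2O[C@@H](c2ccc(O)cc2)[C@@H]1c1c(OS(=O)(=O)O)cc(O)c2c(=O)cc(-c3ccc(O)cc3)oc12 | target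

Total step count: 13. Longest linear sequence: 10 steps (apigenin 7 to 19, steps 4 to 13).

Steps most likely to fail

Step 10. The chiral anion may discriminate the alkene faces poorly because the methide carbon carries no substituent. The quinone methide may also be consumed by alkylating the electron-rich ring of its own precursor, and the basic pyrone carbonyl may tie up the acid. Fallback: setting out from 3 and 13, the cycloaddition is run with achiral diphenyl phosphate in toluene, which relies only on the established acid-catalysed reaction and should give the trans adduct as a racemate, that is 15 together with the mirror-image (2S,3R)-flavan F1. Preparative chromatography on a chiral stationary phase then separates the two, and the route is rejoined at 15.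

Step 11. The C4 cation may lose the C3 proton, giving the 2H-chromene and then a flavylium ion, instead of being captured by water. Hydride may also be taken from C2, or the alcohol may re-ionise under the acidic hydroquinone. Fallback: setting out from 15, DDQ with a large excess of ethylene glycol in homogeneous CH2Cl2 should give the 4-(2-hydroxyethoxy)flavan F2. A second portion of DDQ abstracts the remaining C4 hydride, and the tethered hydroxyl closes onto the oxocarbenium ion to give the C4 ethylene ketal F3, so that no free benzylic alcohol is ever present. Hydrolysis with PPTS in aqueous acetone then returns to the route at 17, bypassing 16 and step 12.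

Step 13. Chloride released from the trichloroethyl group may poison the palladium and leave benzyl ethers uncleaved. Prolonged exposure may instead over-reduce the molecule, by hydrogenolysis of the benzylic C2–O1 bond or saturation of the pyrone alkene. Fallback: the two unmaskings are separated. Setting out from 17, Zn dust and HCO2NH4 in MeOH–THF remove the trichloroethyl group by metal reduction without palladium and should give the ammonium penta-O-benzyl sulfate F4. Hydrogenolysis with H2 (1 atm) over Pd(OH)2/C in THF–MeOH, monitored closely, then returns to the route at 18, which is acidified as in step 13.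

Further compounds
F1 | step 10 | (2S,3R)-enantiomer of 15 | C1c2c(OCc3ccccc3)cc(OCc3ccccc3)cc2O[C@H](c2ccc(OCc3ccccc3)cc2)[C@H]1c1c(OS(=O)(=O)OCC(Cl)(Cl)Cl)cc(OCc2ccccc2)c2c(=O)cc(-c3ccc(OCc4ccccc4)cc3)oc12
F2 | step 11 | 4-(2-hydroxyethoxy) ether of 15, C4 epimer mixture | OCCOC1c2c(OCc3ccccc3)cc(OCc3ccccc3)cc2O[C@@H](c2ccc(OCc3ccccc3)cc2)[C@@H]1c1c(OS(=O)(=O)OCC(Cl)(Cl)Cl)cc(OCc2ccccc2)c2c(=O)cc(-c3ccc(OCc4ccccc4)cc3)oc12
F3 | step 11 | C4 ethylene ketal (spiro-1,3-dioxolane) of 17 | C1COC2(O1)c1c(OCc3ccccc3)cc(OCc3ccccc3)cc1O[C@@H](c1ccc(OCc3ccccc3)cc1)[C@@H]2c1c(OS(=O)(=O)OCC(Cl)(Cl)Cl)cc(OCc2ccccc2)c2c(=O)cc(-c3ccc(OCc4ccccc4)cc3)oc12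
F4 | step 13 | ammonium (2R,3S)-penta-O-benzyl flavanone–flavone 7''-sulfate | O=C1c2c(OCc3ccccc3)cc(OCc3ccccc3)cc2O[C@@H](c2ccc(OCc3ccccc3)cc2)[C@@H]1c1c(OS(=O)(=O)[O-])cc(OCc2ccccc2)c2c(=O)cc(-c3ccc(OCc4ccccc4)cc3)oc12.[NH4+]
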